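The route rests on ring A of unit 2 (C4a, C5, C6, C7, C8, C8a of the 5,7-dihydroxy-4'-methoxyflavone half). This 1,3,5-trioxygenated benzene ring carries C3' of ring B of unit 1 (the 5-hydroxy-7-methoxyflavone half) at C6, between the C5 and C7 oxygens, and its C4a–C8a edge is the C3=C2 double bond of a 4-pyranone.
Disconnection 1 (last ring): ring C of unit 1 is opened to a ring B ethynyl group, CO and 2-iodo-5-methoxyresorcinol diacetate (Pd-catalysed carbonylative annulation). The alkyne goes back to a ring B aldehyde kept as a dioxolane.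
Disconnection 2 (central): ring A of unit 2 is split by a diazo ketone-based Danheiser benzannulation into a 2-diazoacetyl-6-anisyl-4-pyranone (delivers C5, C8, C8a, C4a) and the ring B triisopropylsilyl ynol ether (delivers C6, C7).
Disconnection 3: the pyranone acid comes from anisoylacetone and diethyl oxalate, and the ynol ether from methyl 5-formyl-2-methoxybenzoate by Kowalski ynolate formation.
Order of ring formation: ring C of unit 2, then ring A of unit 2, then ring C of unit 1. Both rings B and ring A of unit 1 are bought as arenes.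
Key step: step 7

Assumption: the target has no stereocentre, and the C3'–C6'' biaryl axis, drawn without configuration, is treated as needing no stereocontrol.

Step 1
Reactants: 1 1-(4-methoxyphenyl)butane-1,3-dione; 2 diethyl oxalate
Product: 3 ethyl 6-(4-methoxyphenyl)-2,4,6-trioxohexanoate (enol tautomers)
Conditions: NaOEt (2.2 equiv), EtOH, 0 → 60 °C; then 2 M HCl
Reagents that add atoms: none
Why: Crossed Claisen condensation under equilibrating ethoxide conditions, in which the non-enolisable oxalate acylates the terminal methyl group of the diketone enolate, a well-precedented outcome because only that product is drained off as a stable doubly enolised salt.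

Step 2
Reactants: 3 ethyl 6-(4-methoxyphenyl)-2,4,6-trioxohexanoate
Product: 4 6-(4-methoxyphenyl)-4-oxo-4H-pyran-2-carboxylic acid
Conditions: conc. HCl, AcOH, reflux
Reagents that add atoms: water, O
Why: Acid-catalysed cyclodehydration of the 1,3,5-triketone (enol oxygen of the aryl ketone onto the C2 ketone, six-membered closure) gives the 4-pyranone, the hot aqueous acid hydrolyses the ester in the same operation, and the aryl methyl ether is inert to HCl.

Step 3
Reactants: 4 6-(4-methoxyphenyl)-4-oxo-4H-pyran-2-carboxylic acid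
Product: 5 6-(4-methoxyphenyl)-4-oxo-4H-pyran-2-carbonyl chloride
Conditions: SOCl2, DMF (cat.), PhMe, 75 °C; evaporate, use crude
Reagents that add atoms: thionyl chloride, O=S(Cl)Cl
Why: Acid chloride formation with thionyl chloride under Vilsmeier-type catalysis, routine for 4-pyranone- and chromone-2-carboxylic acids, whose vinylogous ester carbonyl is not attacked under these conditions.

Step 4
Reactants: 5 6-(4-methoxyphenyl)-4-oxo-4H-pyran-2-carbonyl chloride
Product: 6 2-(diazoacetyl)-6-(4-methoxyphenyl)-4H-pyran-4-one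
Conditions: CH2N2 (Et2O solution, 1.5 equiv), Et3N (1.1 equiv), THF, −10 → 0 °C
Reagents that add atoms: diazomethane, C=[N+]=[N-]
Why: Acylation of diazomethane (first stage of the Arndt–Eistert sequence, Newman–Beal variant), in which triethylamine takes up HCl so that little excess diazomethane is present, the acid chloride has no α-hydrogen from which a ketene could form, and acylation at low temperature should outrun dipolar cycloaddition to the pyranone double bonds.

Step 5
Reactants: 7 methyl 5-formyl-2-methoxybenzoate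
Product: 8 methyl 5-(1,3-dioxolan-2-yl)-2-methoxybenzoate
Conditions: HOCH2CH2OH, TsOH·H2O (cat.), PhMe, reflux (Dean–Stark)
Reagents that add atoms: ethylene glycol, OCCO
Why: Acid-catalysed acetalisation with azeotropic removal of water masks the aldehyde against the organolithium reagents of the next step and leaves the benzoate ester untouched.

Step 6
Reactants: 8 methyl 5-(1,3-dioxolan-2-yl)-2-methoxybenzoate
Product: 11 {[5-(1,3-dioxolan-2-yl)-2-methoxyphenyl]ethynyloxy}triisopropylsilane, via dibromoenolate 9 (not isolated), via lithium ynolate 10 (not isolated)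
Conditions: CH2Br2, LiTMP, THF, −78 °C; 8; LiN(SiMe3)2, −78 → −20 °C; n-BuLi, −78 → 25 °C; i-Pr3SiCl, 0 → 25 °C
Reagents that add atoms: dibromomethane, BrCBr; chlorotriisopropylsilane, CC(C)[Si](Cl)(C(C)C)C(C)C
Why: Kowalski ester homologation stopped at the ynolate stage, in which LiCHBr2 adds to the ester, the dibromo ketone is deprotonated to 9, bromine–lithium exchange triggers a 1,2-shift of the electron-rich aryl group with loss of LiBr to give 10, and the bulky silyl chloride traps 10 on oxygen, while dioxolane and aryl ether tolerate the bases at low temperature.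

Step 7
Reactants: 6 2-(diazoacetyl)-6-(4-methoxyphenyl)-4H-pyran-4-one; 11 {[5-(1,3-dioxolan-2-yl)-2-methoxyphenyl]ethynyloxy}triisopropylsilane
Product: 15 6-[5-(1,3-dioxolan-2-yl)-2-methoxyphenyl]-5-hydroxy-2-(4-methoxyphenyl)-7-(triisopropylsilyloxy)-4H-chromen-4-one, via pyranonylketene 12 (not isolated), via cyclobutenone 13 (not isolated), via dienylketene 14 (not isolated)
Conditions: 11 (1.5 equiv), hν (medium-pressure Hg lamp, Pyrex filter, FEP flow coil), degassed ClCH2CH2Cl, 25 °C; then PhMe, 110 °C
Reagents that add atoms: none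
Why: Light expels N2 from 6 and the pyranonyl group migrates from the carbonyl carbon to the former diazo carbon (photochemical Wolff rearrangement, C8–C8a), giving ketene 12. The electrophilic central carbon of 12 is attacked by the aryl-bearing, nucleophilic carbon of ynol ether 11, so the [2+2] cycloaddition lays down C5–C6 and C7–C8 in cyclobutenone 13. On heating, 13 opens reversibly in a 4π electrocyclic reaction (the old CO–CH bond breaks) to dienylketene 14, and ring A closes by 6π electrocyclisation of the ketene carbon onto C3 of the pyranone (C4a–C5), after which tautomerisation gives the hydrogen-bonded 5-phenol. The closest known reaction is the second-generation Danheiser benzannulation of vinyl, aryl and heteroaryl diazomethyl ketones with siloxyalkynes and ynamides; here the C2=C3 bond of the 4-pyranone takes the part of the vinyl group. The one selectivity required, aryl group between hydroxyl and silyloxy group, is secured by the polarisation of the ynol ether, and the 6π closure has a single terminus, C3, which is the electron-rich β-carbon of the ring enol ether; no stereocentre is created, as the C4 centre of 13 vanishes on ring opening. Pyrex-filtered light in a thin flow film limits absorption by the anisylpyranone and by the flavone formed, and the excess of 11 keeps 12 from dimerising or acylating the product phenol.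

Step 8
Reactants: 15 6-[5-(1,3-dioxolan-2-yl)-2-methoxyphenyl]-5-hydroxy-2-(4-methoxyphenyl)-7-(triisopropylsilyloxy)-4H-chromen-4-one
Product: 16 3-[5-hydroxy-2-(4-methoxyphenyl)-4-oxo-7-(triisopropylsilyloxy)-4H-chromen-6-yl]-4-methoxybenzaldehyde
Conditions: 1 M HCl, THF, 25 °C
Reagents that add atoms: water, O
Why: Mild acid-catalysed acetal hydrolysis, to which the aryl triisopropylsilyl ether and the flavone are stable at room temperature.

Step 9
Reactants: 16 3-[5-hydroxy-2-(4-methoxyphenyl)-4-oxo-7-(triisopropylsilyloxy)-4H-chromen-6-yl]-4-methoxybenzaldehyde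
Product: 17 6-(5-ethynyl-2-methoxyphenyl)-5-hydroxy-2-(4-methoxyphenyl)-7-(triisopropylsilyloxy)-4H-chromen-4-one
Conditions: MeC(O)C(N2)P(O)(OMe)2, K2CO3 (3 equiv), MeOH/THF, 0 → 25 °C
Reagents that add atoms: dimethyl (1-diazo-2-oxopropyl)phosphonate, COP(=O)(OC)C(=[N+]=[N-])C(C)=O
Why: Ohira–Bestmann variant of the Seyferth–Gilbert homologation, in which methanolysis frees the diazomethylphosphonate anion, its adduct with the non-enolisable aldehyde collapses to an alkylidene carbene that gives the terminal alkyne by 1,2-hydrogen shift, the chelated 5-hydroxyl only consumes base, and the silyl ether, shielded by its isopropyl groups and the neighbouring C6 aryl group, should outlast carbonate in methanol.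

Step 10
Reactants: 18 5-methoxyresorcinol
Product: 19 2-iodo-5-methoxybenzene-1,3-diol
Conditions: I2, NaHCO3, THF/H2O, 0 °C
Reagents that add atoms: iodine, II
Why: Electrophilic aromatic iodination under bicarbonate buffering, which as with resorcinol itself should favour the position flanked by the two hydroxyl groups, and the symmetric 2-iodo isomer can be freed from any 4-iodo isomer by crystallisation or chromatography.

Step 11
Reactants: 19 2-iodo-5-methoxybenzene-1,3-diol
Product: 20 2-iodo-5-methoxy-1,3-phenylene diacetate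
Conditions: Ac2O, pyridine, 0 → 25 °C
Reagents that add atoms: acetic anhydride, CC(=O)OC(C)=O
Why: O-acetylation gives an aryl iodide that is less electron-rich and less prone to oxidation and deiodination than the free iodoresorcinol, and iodophenol acetates are the substrate type for which the mild carbonylative flavone annulation is established.

Step 12
Reactants: 17 6-(5-ethynyl-2-methoxyphenyl)-5-hydroxy-2-(4-methoxyphenyl)-7-(triisopropylsilyloxy)-4H-chromen-4-one; 20 2-iodo-5-methoxy-1,3-phenylene diacetate
Product: 22 5-hydroxy-6-[5-(5-hydroxy-7-methoxy-4-oxo-4H-chromen-2-yl)-2-methoxyphenyl]-2-(4-methoxyphenyl)-7-(triisopropylsilyloxy)-4H-chromen-4-one, via dihydroxyaryl ynone 21 (not isolated)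
Conditions: CO (1 atm), PdCl2(PPh3)2, dppp, thiourea (5 mol % each), Et2NH, DBU (2 equiv), THF, 40 °C
Reagents that add atoms: carbon monoxide, [C-]#[O+]
Why: Pd-catalysed carbonylative Sonogashira-type coupling and annulation, in which zerovalent palladium inserts into the carbon–iodine bond, CO insertion and alkynylation build the ynone, diethylamine removes both acetates to give 21, and amine-mediated conjugate addition–elimination closes ring C of unit 1 in the 6-endo sense (flavone, not aurone), while the symmetry of 20 makes either phenol deliver the 5-hydroxy-7-methoxy pattern.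

Step 13
Reactants: 22 5-hydroxy-6-[5-(5-hydroxy-7-methoxy-4-oxo-4H-chromen-2-yl)-2-methoxyphenyl]-2-(4-methoxyphenyl)-7-(triisopropylsilyloxy)-4H-chromen-4-one
Product: 23 5,7-dihydroxy-6-[5-(5-hydroxy-7-methoxy-4-oxo-4H-chromen-2-yl)-2-methoxyphenyl]-2-(4-methoxyphenyl)-4H-chromen-4-one (CNP0281098.0)
Conditions: Bu4NF, AcOH (1.2 equiv each), THF, 0 °C
Reagents that add atoms: none
Why: Fluoride-induced cleavage of the aryl silyl ether, buffered with acetic acid so that neither flavone sees a strong base.

Compound list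
1 | 1-(4-methoxyphenyl)butane-1,3-dione | COc1ccc(C(=O)CC(C)=O)cc1 | starting material
2 | diethyl oxalate | CCOC(=O)C(=O)OCC | starting material
3 | ethyl 6-(4-methoxyphenyl)-2,4,6-trioxohexanoate | CCOC(=O)C(=O)CC(=O)CC(=O)c1ccc(OC)cc1 | intermediate
4 | 6-(4-methoxyphenyl)-4-oxo-4H-pyran-2-carboxylic acid | COc1ccc(-c2cc(=O)cc(C(=O)O)o2)cc1 | intermediate
5 | 6-(4-methoxyphenyl)-4-oxo-4H-pyran-2-carbonyl chloride | COc1ccc(-c2cc(=O)cc(C(=O)Cl)o2)cc1 | intermediate
6 | 2-(diazoacetyl)-6-(4-methoxyphenyl)-4H-pyran-4-one | COc1ccc(-c2cc(=O)cc(C(=O)C=[N+]=[N-])o2)cc1 | intermediate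
7 | methyl 5-formyl-2-methoxybenzoate | COC(=O)c1cc(C=O)ccc1OC | starting material
8 | methyl 5-(1,3-dioxolan-2-yl)-2-methoxybenzoate | COC(=O)c1cc(C2OCCO2)ccc1OC | intermediate
9 | lithium 2,2-dibromo-1-[5-(1,3-dioxolan-2-yl)-2-methoxyphenyl]ethen-1-olate | COc1ccc(C2OCCO2)cc1C([O-])=C(Br)Br.[Li+] | intermediate
10 | lithium 2-[5-(1,3-dioxolan-2-yl)-2-methoxyphenyl]ethyn-1-olate | COc1ccc(C2OCCO2)cc1C#C[O-].[Li+] | intermediate
11 | {[5-(1,3-dioxolan-2-yl)-2-methoxyphenyl]ethynyloxy}triisopropylsilane | COc1ccc(C2OCCO2)cc1C#CO[Si](C(C)C)(C(C)C)C(C)C | intermediate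
12 | [6-(4-methoxyphenyl)-4-oxo-4H-pyran-2-yl]ketene | COc1ccc(-c2cc(=O)cc(C=C=O)o2)cc1 | intermediate
13 | 2-[5-(1,3-dioxolan-2-yl)-2-methoxyphenyl]-4-[6-(4-methoxyphenyl)-4-oxo-4H-pyran-2-yl]-3-(triisopropylsilyloxy)cyclobut-2-en-1-one (racemic) | COc1ccc(-c2cc(=O)cc(C3C(=O)C(-c4cc(C5OCCO5)ccc4OC)=C3O[Si](C(C)C)(C(C)C)C(C)C)o2)cc1 | intermediate
14 | (E)-2-[5-(1,3-dioxolan-2-yl)-2-methoxyphenyl]-4-[6-(4-methoxyphenyl)-4-oxo-4H-pyran-2-yl]-3-(triisopropylsilyloxy)buta-1,3-dien-1-one (pyranonyl group cis to the ketene-bearing carbon) | COc1ccc(-c2cc(=O)cc(/C=C(/O[Si](C(C)C)(C(C)C)C(C)C)C(=C=O)c3cc(C4OCCO4)ccc3OC)o2)cc1 | intermediate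
15 | 6-[5-(1,3-dioxolan-2-yl)-2-methoxyphenyl]-5-hydroxy-2-(4-methoxyphenyl)-7-(triisopropylsilyloxy)-4H-chromen-4-one | COc1ccc(-c2cc(=O)c3c(O)c(-c4cc(C5OCCO5)ccc4OC)c(O[Si](C(C)C)(C(C)C)C(C)C)cc3o2)cc1 | intermediate
16 | 3-[5-hydroxy-2-(4-methoxyphenyl)-4-oxo-7-(triisopropylsilyloxy)-4H-chromen-6-yl]-4-methoxybenzaldehyde | COc1ccc(-c2cc(=O)c3c(O)c(-c4cc(C=O)ccc4OC)c(O[Si](C(C)C)(C(C)C)C(C)C)cc3o2)cc1 | intermediate
17 | 6-(5-ethynyl-2-methoxyphenyl)-5-hydroxy-2-(4-methoxyphenyl)-7-(triisopropylsilyloxy)-4H-chromen-4-one | COc1ccc(-c2cc(=O)c3c(O)c(-c4cc(C#C)ccc4OC)c(O[Si](C(C)C)(C(C)C)C(C)C)cc3o2)cc1 | intermediate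
18 | 5-methoxyresorcinol | COc1cc(O)cc(O)c1 | starting material
19 | 2-iodo-5-methoxybenzene-1,3-diol | COc1cc(O)c(I)c(O)c1 | intermediate
20 | 2-iodo-5-methoxy-1,3-phenylene diacetate | COc1cc(OC(C)=O)c(I)c(OC(C)=O)c1 | intermediate
21 | 6-{5-[3-(2,6-dihydroxy-4-methoxyphenyl)-3-oxoprop-1-ynyl]-2-methoxyphenyl}-5-hydroxy-2-(4-methoxyphenyl)-7-(triisopropylsilyloxy)-4H-chromen-4-one | COc1ccc(-c2cc(=O)c3c(O)c(-c4cc(C#CC(=O)c5c(O)cc(OC)cc5O)ccc4OC)c(O[Si](C(C)C)(C(C)C)C(C)C)cc3o2)cc1 | intermediate
22 | 5-hydroxy-6-[5-(5-hydroxy-7-methoxy-4-oxo-4H-chromen-2-yl)-2-methoxyphenyl]-2-(4-methoxyphenyl)-7-(triisopropylsilyloxy)-4H-chromen-4-one | COc1ccc(-c2cc(=O)c3c(O)c(-c4cc(-c5cc(=O)c6c(O)cc(OC)cc6o5)ccc4OC)c(O[Si](C(C)C)(C(C)C)C(C)C)cc3o2)cc1 | intermediate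
23 | 5,7-dihydroxy-6-[5-(5-hydroxy-7-methoxy-4-oxo-4H-chromen-2-yl)-2-methoxyphenyl]-2-(4-methoxyphenyl)-4H-chromen-4-one | COc1ccc(-c2cc(=O)c3c(O)c(-c4cc(-c5cc(=O)c6c(O)cc(OC)cc6o5)ccc4OC)c(O)cc3o2)cc1 | target

Total step count: 13.
Longest linear sequence: 9 steps (1 → 3 → 4 → 5 → 6 → 15 → 16 → 17 → 22 → 23).

Steps most likely to fail

Step 7.
- **Risk:** The anisylpyranone chromophore of 6 and the flavone chromophore of the growing product may compete for the light. Nitrogen loss could then stall or the pyranone could photoisomerise. The ketene may also dimerise before it meets the ortho-substituted arylynol ether.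
- **Fallback:** It sets out from diazo ketone 6 (with 11 as partner), comes back at 15, and makes the ketene in the dark.
  - The Wolff rearrangement of 6 is run separately with PhCO2Ag in aqueous dioxane under ultrasound at 25 °C. Water traps the ketene as [6-(4-methoxyphenyl)-4-oxo-4H-pyran-2-yl]acetic acid F1.
  - (COCl)2 with catalytic DMF in CH2Cl2 at 0 °C converts it into [6-(4-methoxyphenyl)-4-oxo-4H-pyran-2-yl]acetyl chloride F2.
  - Slow addition of i-Pr2NEt to F2 and an excess of 11 in toluene at 0–25 °C generates 12 by dehydrochlorination.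
  - The [2+2] adduct 13 can then be isolated. Its thermal rearrangement through 14 (toluene or xylene, 110–140 °C) can be optimised on its own to give 15.

Step 12.
- **Risk:** Oxidative addition into the doubly ortho-substituted aryl iodide may be slow and accompanied by reductive loss of iodine. The acylpalladium species may be captured by diethylamine instead of by the alkyne. The ynone may close in the 5-exo sense.
- **Fallback:** It sets out from aldehyde 16, comes back at target 23, and builds ring C of unit 1 by the chalcone route.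
  - Purchased 2',6'-dihydroxy-4'-methoxyacetophenone is mono-protected (MeOCH2Cl, i-Pr2NEt, CH2Cl2, 0 °C; the second hydroxyl stays chelated) to 1-[2-hydroxy-4-methoxy-6-(methoxymethoxy)phenyl]ethan-1-one F3.
  - Claisen–Schmidt condensation of F3 with 16 (KOH, EtOH, 25 °C) also strips the silyl ether. The resulting 7-phenoxide protects the flavone of unit 2 from hydroxide. The product is the (E)-2'-hydroxychalcone F4.
  - Oxidative cyclisation with catalytic I2 in DMSO at 120 °C gives the 5-O-methoxymethyl biflavone F5.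
  - HCl in MeOH at 50 °C removes the acetal protecting group to give 23.

Step 6.
- **Risk:** The tetrahedral adduct may collapse or be deprotonated incompletely. The carbenoid may be protonated before the aryl shift. The ynolate may be silylated on carbon instead of oxygen.
- **Fallback:** It sets out from ester 8, comes back at ynolate 10 and then 11, and reaches the ynolate by oxidation of an acetylide.
  - LiAlH4 in THF at 0 °C gives [5-(1,3-dioxolan-2-yl)-2-methoxyphenyl]methanol F6.
  - MnO2 in CH2Cl2 gives 5-(1,3-dioxolan-2-yl)-2-methoxybenzaldehyde F7.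
  - The Ohira–Bestmann reagent with K2CO3 in MeOH gives 2-(3-ethynyl-4-methoxyphenyl)-1,3-dioxolane F8.
  - F8 is deprotonated with n-BuLi in THF at −78 °C. The acetylide is oxidised with t-BuOOLi (from anhydrous t-BuOOH and LiN(SiMe3)2, −78 → 0 °C) to 10, which i-Pr3SiOTf traps at −78 °C as 11.

Further compounds
F1 | step 7 | [6-(4-methoxyphenyl)-4-oxo-4H-pyran-2-yl]acetic acid | COc1ccc(-c2cc(=O)cc(CC(=O)O)o2)cc1
F2 | step 7 | [6-(4-methoxyphenyl)-4-oxo-4H-pyran-2-yl]acetyl chloride | COc1ccc(-c2cc(=O)cc(CC(=O)Cl)o2)cc1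
F3 | step 12 | 1-[2-hydroxy-4-methoxy-6-(methoxymethoxy)phenyl]ethan-1-one | CC(=O)c1c(O)cc(OC)cc1OCOC
F4 | step 12 | 5,7-dihydroxy-6-{5-[(E)-3-[2-hydroxy-4-methoxy-6-(methoxymethoxy)phenyl]-3-oxoprop-1-enyl]-2-methoxyphenyl}-2-(4-methoxyphenyl)-4H-chromen-4-one | COc1ccc(-c2cc(=O)c3c(O)c(-c4cc(/C=C/C(=O)c5c(O)cc(OC)cc5OCOC)ccc4OC)c(O)cc3o2)cc1
F5 | step 12 | 5,7-dihydroxy-6-{2-methoxy-5-[7-methoxy-5-(methoxymethoxy)-4-oxo-4H-chromen-2-yl]phenyl}-2-(4-methoxyphenyl)-4H-chromen-4-one | COc1ccc(-c2cc(=O)c3c(O)c(-c4cc(-c5cc(=O)c6c(OCOC)cc(OC)cc6o5)ccc4OC)c(O)cc3o2)cc1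
F6 | step 6 | [5-(1,3-dioxolan-2-yl)-2-methoxyphenyl]methanol | COc1ccc(C2OCCO2)cc1CO
F7 | step 6 | 5-(1,3-dioxolan-2-yl)-2-methoxybenzaldehyde | COc1ccc(C2OCCO2)cc1C=O
F8 | step 6 | 2-(3-ethynyl-4-methoxyphenyl)-1,3-dioxolane | COc1ccc(C2OCCO2)cc1C#C
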